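All runs were computed with constants of no real substance; the scatter is artificial.

The vessel is closed and stirred. Beta, theta, zeta and gamma each run in such a vessel for 2.0 h, with 1.5 M starting material and 0.450 M protic impurity, at reagent charges from 0.0600 M to 1.50 M.

all flasks: starting material 1.5 M
- teal: reagent 0.067 M; protic impurity 0.45 M; run made earlier
- amber: reagent 2.2 M; protic impurity 0.45 M; run made earlier
- beta: reagent 0.0600 M; protic impurity 0.450 M; time 2.0 h
- theta: reagent 0.150 M; protic impurity 0.450 M; time 2.0 h
- zeta: reagent 0.500 M; protic impurity 0.450 M; time 2.0 h
- gamma: reagent 1.50 M; protic impurity 0.450 M; time 2.0 h

| run | time / min | target / % |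
|---|---|---|
| teal | 6.00 | 0.1 |
| teal | 12.0 | 0.1 |
| teal | 20.0 | 0.4 |
| teal | 30.0 | 0.9 |
| teal | 50.0 | 0 |
| teal | 80.0 | 0 |
| amber | 6.00 | 0 |
| amber | 15.0 | 2.3 |
| amber | 30.0 | 5.1 |
| amber | 50.0 | 8.7 |
| amber | 60.0 | 11.2 |
| amber | 80.0 | 13.2 |

(each reading ± 0.5 percentage points)

- what is said of target includes idle adduct
- the earlier runs were read with a standard deviation of 0.5 percentage points
- steps that have been proposed: starting material + reagent -> intermediate A; intermediate A -> intermediate B; intermediate B <-> intermediate C; intermediate A -> target; target <-> intermediate C; target -> over-reaction product; reagent + target <-> idle adduct; starting material + protic impurity -> quenched substrate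
- "hardly changes" means that all values lie within two and a half points (for a concentration: within two and a half percent of the largest)

1. amount of target at the end, in percent of the starting material charged for beta, theta, zeta, gamma, in this order
2. the shape of the row from first to last (falls all the way / rises, then falls / rises all the way / falls, then rises / hardly changes)

The amber run reads 5.1% target at 30.0 min and 13.2% at 80.0 min, so its target grows nearly in step with time. Dividing its last reading by its reagent charge and its time gives a rate per unit of reagent, κ = 7.50 × 10⁻⁴ /M/min. The earlier amber reading gives 7.73 × 10⁻⁴ /M/min.

The reckoning here folds the givens into κ·c(reagent)·t, which for gamma is 13.5%. This is the dose number D, the run time counted in lifetimes of starting material toward target. Gamma's D is below one, so D is read directly as the fraction standing as target. Beta, theta and zeta get 0.540%, 1.35% and 4.50%, and the row rises.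

Is one number enough? Amber carried 0.45 M protic impurity, the charge of the asked flasks, so κ was read with that charge in place. The first power of reagent remains untested: teal's D at 80.0 min is 0.402%, against a scatter of 0.5 percentage points.

The forecast gives 0.4%, 1.2%, 4.2% and 12.5%, rises all the way, lying under D at gamma, at zeta, at theta and at beta. Its ground for the top of the row: “Nothing suggests a high-reagent penalty, because amber is the best run so far.”

The flask gives 0.617%, 1.52%, 4.77% and 12.1%, rises all the way, the shape the forecast gave.

    starting material + reagent → intermediate A (k = 0.00761 /M/min)
    intermediate A → intermediate B (k = 0.00960 /min)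
    intermediate B ⇌ intermediate C (K = 0.705, k = 0.0424 /min)
    intermediate A → target (k = 0.0167 /min)
    target ⇌ intermediate C (K = 0.267, k = 0.0208 /min)
    target → over-reaction product (k = 0.0174 /min)
    reagent + target ⇌ idle adduct, settled at all times (K = 0.140 /M)
    starting material + protic impurity → quenched substrate (k = 0.0829 /M/min)

Target over D is 0.896 in gamma, which ended with over-reaction product at 13.3% and starting material at 25.4%, and 1.14 in beta. In beta the step to quenched substrate ran while protic impurity was there: at 1.00 h quenched substrate stood at 29.9%, and protic impurity at 0.404% of its charge. In the second hour the steps from intermediate A to target and from target to over-reaction product ran on, and beta ended with over-reaction product at 0.705% beside target at 0.617%.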